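Ring A (C1–C5, C10) is opened across C4–C5 and C1–C10, so that the trans-related pair C10 (quaternary; methyl and acyl carbon C9) and C5 (CH carrying C6) becomes the alkene of an (E)-2-methyl-2-enal. One catalytic enantioselective Diels–Alder reaction of (E)-2-methylhepta-2,6-dienal with a 1-(acylamino)-3-silyloxybutadiene closes the six-membered ring and fixes both stereocentres. C9 is left as a formyl group and C3 as a masked ketone through which the C4 methyls are later introduced. The terminal alkene of the enal is the latent C8 methyl ketone. The C11–C15 chain is built from C9 by Grignard addition and enolate alkylation with a bromide made from prenyl acetate.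

Key step: step 5

Remark on locants: ring A = C1–C5 and C10; C4 carries the gem-dimethyl group; C5 carries C6–C7–C8(=O)–CH3; C10 carries its methyl and C9(=O)–C11–C12–C13(CH3)=C14–C15–OAc.
Remark on precursor design: the diene nitrogen is carried as a benzyl methyl carbamate, not as a dialkylamine. A basic, very electron-rich dialkylamino diene would bind the chromium Lewis acid and add to the enal without it, and the acylamino dienes are the class for which the salen catalysis is established.
Assumption: the facial sense of the salen catalyst with this enal is assigned by analogy. The (S,S) complex is written, and the equally available (R,R) complex would be used if a first run shows the opposite sense. Salen = dianion of (1S,2S)-N,N'-bis(3,5-di-tert-butylsalicylidene)cyclohexane-1,2-diamine.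
Remark: the carbinol carbon C9 is formed unselectively in step 6 and is carried as both epimers (compounds 10–19) until it becomes the ketone in step 12.

Step 1
Reactants: 1 pent-4-enal; 2 2-(triphenylphosphoranylidene)propanal
Product: 3 (E)-2-methylhepta-2,6-dienal
Conditions: toluene, 90 °C
Reagents that add atoms: none
Why: Wittig olefination with the stabilised formyl ylide should give the (E)-trisubstituted enal under thermodynamic control of the oxaphosphetane stage, and the conjugated product is too unreactive to be homologated again.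

Step 2
Reactants: 4 (E)-4-methoxybut-3-en-2-one; 5 benzylamine
Product: 6 (Z)-4-(benzylamino)but-3-en-2-one
Conditions: CH2Cl2, 0 °C → rt
Reagents that add atoms: none
Why: Conjugate addition–elimination at the β-alkoxy enone exchanges methoxide for the amine and should give the hydrogen-bonded (Z)-enaminone.

Step 3
Reactants: 6 (Z)-4-(benzylamino)but-3-en-2-one
Product: 7 methyl benzyl[(E)-3-oxobut-1-en-1-yl]carbamate
Conditions: NaH, THF, 0 °C; ClCO2Me, 0 °C → rt
Reagents that add atoms: methyl chloroformate, COC(=O)Cl
Why: N-acylation of the sodium salt of a secondary enaminone with a chloroformate; the delocalised anion has no fixed alkene geometry, so the less crowded (E)-vinylogous imide should result.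

Step 4
Reactants: 7 methyl benzyl[(E)-3-oxobut-1-en-1-yl]carbamate
Product: 8 methyl benzyl[(1E)-3-(tert-butyldimethylsilyloxy)buta-1,3-dien-1-yl]carbamate
Conditions: NaN(SiMe3)2, THF, −78 °C; t-BuMe2SiCl, −78 °C → rt
Reagents that add atoms: tert-butyldimethylsilyl chloride, CC(C)(C)[Si](C)(C)Cl
Why: Kinetic deprotonation of the methyl ketone and O-silylation of the enolate (silyl enol ether formation) should give the 1-amino-3-silyloxydiene with the (E)-enamide bond retained.

Step 5
Reactants: 3 (E)-2-methylhepta-2,6-dienal; 8 methyl benzyl[(1E)-3-(tert-butyldimethylsilyloxy)buta-1,3-dien-1-yl]carbamate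
Product: 9 methyl benzyl[(1R,5R,6S)-5-(but-3-en-1-yl)-3-(tert-butyldimethylsilyloxy)-6-formyl-6-methylcyclohex-2-en-1-yl]carbamate (endo adduct)
Conditions: (S,S)-(salen)CrSbF6 (5 mol %), 4 Å MS, CH2Cl2, −20 °C → rt
Reagents that add atoms: none
Why: The cationic salen complex of trivalent chromium binds the formyl oxygen of 3, and the diene adds in a concerted but asynchronous [4+2] cycloaddition in which its CH2 terminus (C4) attacks the β-carbon C5 while the nitrogen-bearing carbon C1 bonds to C10. The closest known reaction is this same salen–chromium-catalysed Diels–Alder reaction of 1-(acylamino)-3-silyloxydienes with 2-substituted acroleins; the β-alkyl group of 3 is expected to lower the rate without changing the course. Ring A closes by intermolecular cycloaddition, with C4–C5 and C1–C10 formed in the same step. C5 and C10 are related by suprafacial addition to the (E)-alkene (C6 and C9 trans, C6 and the C10 methyl cis) and are set in the absolute sense by the chiral salen ligand, which blocks one face of the bound enal; C1 follows from the endo position of the formyl group and is erased in step 7. The regioselectivity that the step needs is secured by the polarisation of the diene (donor nitrogen at C1, silyloxy at C3), and the carbamate on nitrogen keeps the uncatalysed racemic reaction slow.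

Step 6
Reactants: 9 methyl benzyl[(1R,5R,6S)-5-(but-3-en-1-yl)-3-(tert-butyldimethylsilyloxy)-6-formyl-6-methylcyclohex-2-en-1-yl]carbamate
Product: 11 1-[(1S,2R,6R)-2-[benzyl(methyl)amino]-6-(but-3-en-1-yl)-4-(tert-butyldimethylsilyloxy)-1-methylcyclohex-3-en-1-yl]ethan-1-ol (both C9 epimers), via hydroxy carbamate 10 (not isolated)
Conditions: MeMgBr, THF, −78 → 0 °C; then LiAlH4, 65 °C; aq. NaOH work-up
Reagents that add atoms: methylmagnesium bromide, C[Mg]Br
Why: Grignard addition to the non-enolisable aldehyde brings in C11 and leaves C9 as an uncontrolled carbinol centre that is oxidised away in step 12, and LiAlH4 reduction then turns the carbamate (open or closed onto the alkoxide as a cyclic urethane) into a basic N-methyl amine while the silyl enol ether survives.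

Step 7
Reactants: 11 1-[(1S,2R,6R)-2-[benzyl(methyl)amino]-6-(but-3-en-1-yl)-4-(tert-butyldimethylsilyloxy)-1-methylcyclohex-3-en-1-yl]ethan-1-ol (both C9 epimers)
Product: 12 (4S,5R)-5-(but-3-en-1-yl)-4-(1-hydroxyethyl)-4-methylcyclohex-2-en-1-one (both C9 epimers)
Conditions: 48% aq. HF, MeCN, 0 °C → rt
Reagents that add atoms: none
Why: Acid hydrolysis of the silyl enol ether to the C3 ketone followed by β-elimination of the protonated amine from C1 should give the C1=C2 enone, and C5 and C10 cannot epimerise because neither is α to the carbonyl.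

Step 8
Reactants: 12 (4S,5R)-5-(but-3-en-1-yl)-4-(1-hydroxyethyl)-4-methylcyclohex-2-en-1-one (both C9 epimers)
Product: 13 (4S,5R)-5-(but-3-en-1-yl)-4-methyl-4-[1-(triethylsilyloxy)ethyl]cyclohex-2-en-1-one (both C9 epimers)
Conditions: Et3SiOTf, 2,6-lutidine, CH2Cl2, −78 °C
Reagents that add atoms: triethylsilyl trifluoromethanesulfonate, CC[Si](CC)(CC)OS(=O)(=O)C(F)(F)F
Why: Silyl triflate silylation of the hindered secondary alcohol protects the C9 oxygen against O-methylation and against vinylogous retro-aldol loss of C9 in the base step that follows.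

Step 9
Reactants: 13 (4S,5R)-5-(but-3-en-1-yl)-4-methyl-4-[1-(triethylsilyloxy)ethyl]cyclohex-2-en-1-one (both C9 epimers)
Product: 15 (4R,5S)-5-(but-3-en-1-yl)-4,6,6-trimethyl-4-[1-(triethylsilyloxy)ethyl]cyclohex-2-en-1-one (both C9 epimers), via monomethyl enone 14 (not isolated)
Conditions: LiN(iPr)2, THF, −78 °C; MeI; then LiN(iPr)2, −78 °C; MeI, DMPU, −78 → 0 °C
Reagents that add atoms: iodomethane, CI
Why: Enolate alkylation at C4, the only enolisable carbon because C10 is quaternary and rules out γ-deprotonation, carried out twice in one flask should give the gem-dimethyl group; the transient C4 centre vanishes with the second methyl and the descriptors change only through ligand priorities.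

Step 10
Reactants: 15 (4R,5S)-5-(but-3-en-1-yl)-4,6,6-trimethyl-4-[1-(triethylsilyloxy)ethyl]cyclohex-2-en-1-one (both C9 epimers)
Product: 16 (3S,4R)-3-(but-3-en-1-yl)-2,2,4-trimethyl-4-[1-(triethylsilyloxy)ethyl]cyclohexan-1-one (both C9 epimers)
Conditions: Li, NH3(l), THF, t-BuOH (1 equiv), −78 °C; NH4Cl
Reagents that add atoms: none
Why: Dissolving-metal conjugate reduction (Birch-type) saturates only the electron-poor C1=C2 bond by way of the radical anion and the lithium enolate, leaves the isolated terminal alkene and the silyl ether untouched, and creates no stereocentre.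

Step 11
Reactants: 16 (3S,4R)-3-(but-3-en-1-yl)-2,2,4-trimethyl-4-[1-(triethylsilyloxy)ethyl]cyclohexan-1-one (both C9 epimers)
Product: 19 1-[(1R,2R)-2-(but-3-en-1-yl)-1,3,3-trimethylcyclohexyl]ethan-1-ol (both C9 epimers), via hydrazone 17 (not isolated), via triethylsilyl ether 18 (not isolated)
Conditions: N2H4·H2O, KOH, diethylene glycol, argon, 130 °C then 200 °C; then 2 M HCl, THF, rt
Reagents that add atoms: none
Why: Wolff–Kishner reduction (Huang-Minlon procedure) removes the C3 carbonyl, which sits in the same environment as the carbonyl of 4,4-dimethyl-3-keto steroids where this reduction is routine, and the acid treatment then cleaves the triethylsilyl ether.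

Step 12
Reactants: 19 1-[(1R,2R)-2-(but-3-en-1-yl)-1,3,3-trimethylcyclohexyl]ethan-1-ol (both C9 epimers)
Product: 20 1-[(1R,2R)-2-(but-3-en-1-yl)-1,3,3-trimethylcyclohexyl]ethan-1-one
Conditions: Dess–Martin periodinane, NaHCO3, CH2Cl2, rt
Reagents that add atoms: none
Why: Dess–Martin oxidation of the hindered secondary alcohol should convert both C9 epimers into the single methyl ketone without touching the alkene.

Step 13
Reactants: 21 prenyl acetate
Product: 22 (E)-4-hydroxy-3-methylbut-2-en-1-yl acetate
Conditions: SeO2 (cat.), t-BuOOH, salicylic acid (cat.), CH2Cl2, rt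
Reagents that add atoms: tert-butyl hydroperoxide, CC(C)(C)OO; selenium dioxide, O=[Se]=O (catalytic oxygen carrier)
Why: Selenium dioxide allylic oxidation (ene reaction, then [2,3]-sigmatropic shift) attacks the (E)-methyl group of a trisubstituted alkene and should give the (E)-allylic alcohol.

Step 14
Reactants: 22 (E)-4-hydroxy-3-methylbut-2-en-1-yl acetate
Product: 23 (E)-4-bromo-3-methylbut-2-en-1-yl acetate
Conditions: CBr4, PPh3, CH2Cl2, 0 °C
Reagents that add atoms: carbon tetrabromide, BrC(Br)(Br)Br
Why: Appel bromination replaces the primary allylic hydroxyl by bromide through SN2 displacement of the oxyphosphonium group, without allylic shift or loss of the (E) geometry.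

Step 15
Reactants: 20 1-[(1R,2R)-2-(but-3-en-1-yl)-1,3,3-trimethylcyclohexyl]ethan-1-one; 23 (E)-4-bromo-3-methylbut-2-en-1-yl acetate
Product: 24 (E)-6-[(1R,2R)-2-(but-3-en-1-yl)-1,3,3-trimethylcyclohexyl]-3-methyl-6-oxohex-2-en-1-yl acetate
Conditions: LiN(iPr)2, THF, −78 °C; 23, DMPU, −78 → −20 °C
Reagents that add atoms: none
Why: The ketone has α-hydrogens only on C11, so its lithium enolate forms regiospecifically, and SN2 alkylation by the primary allylic bromide, which should outpace attack on the acetate, forms C11–C12 with the (E)-alkene carried over unchanged.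

Step 16
Reactants: 24 (E)-6-[(1R,2R)-2-(but-3-en-1-yl)-1,3,3-trimethylcyclohexyl]-3-methyl-6-oxohex-2-en-1-yl acetate
Product: 25 (E)-3-methyl-6-oxo-6-[(1R,2R)-1,3,3-trimethyl-2-(3-oxobutyl)cyclohexyl]hex-2-en-1-yl acetate (target)
Conditions: PdCl2 (10 mol %), CuCl, O2 (1 atm), DMF/H2O 7:1, rt
Reagents that add atoms: water, O
Why: Wacker oxidation should convert the monosubstituted alkene into the C8 methyl ketone with Markovnikov selectivity, while the trisubstituted alkene of the allylic acetate is too hindered to bind divalent palladium in competition.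

Compound list
1 | pent-4-enal | C=CCCC=O | starting material
2 | 2-(triphenylphosphoranylidene)propanal | CC(C=O)=P(c1ccccc1)(c1ccccc1)c1ccccc1 | starting material
3 | (E)-2-methylhepta-2,6-dienal | O=C/C(C)=C/CCC=C | intermediate
4 | (E)-4-methoxybut-3-en-2-one | CO/C=C/C(C)=O | starting material
5 | benzylamine | NCc1ccccc1 | starting material
6 | (Z)-4-(benzylamino)but-3-en-2-one | CC(=O)/C=C\NCc1ccccc1 | intermediate
7 | methyl benzyl[(E)-3-oxobut-1-en-1-yl]carbamate | COC(=O)N(Cc1ccccc1)/C=C/C(C)=O | intermediate
8 | methyl benzyl[(1E)-3-(tert-butyldimethylsilyloxy)buta-1,3-dien-1-yl]carbamate | COC(=O)N(Cc1ccccc1)/C=C/C(=C)O[Si](C)(C)C(C)(C)C | intermediate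
9 | methyl benzyl[(1R,5R,6S)-5-(but-3-en-1-yl)-3-(tert-butyldimethylsilyloxy)-6-formyl-6-methylcyclohex-2-en-1-yl]carbamate (N and CHO cis, CHO and butenyl trans) | O=C[C@]1(C)[C@H](N(Cc2ccccc2)C(=O)OC)C=C(O[Si](C)(C)C(C)(C)C)C[C@H]1CCC=C | intermediate
10 | methyl benzyl[(1R,5R,6S)-5-(but-3-en-1-yl)-3-(tert-butyldimethylsilyloxy)-6-(1-hydroxyethyl)-6-methylcyclohex-2-en-1-yl]carbamate (both C9 epimers; present as its magnesium alkoxide) | CC(O)[C@]1(C)[C@H](N(Cc2ccccc2)C(=O)OC)C=C(O[Si](C)(C)C(C)(C)C)C[C@H]1CCC=C | intermediate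
11 | 1-[(1S,2R,6R)-2-[benzyl(methyl)amino]-6-(but-3-en-1-yl)-4-(tert-butyldimethylsilyloxy)-1-methylcyclohex-3-en-1-yl]ethan-1-ol (both C9 epimers) | CC(O)[C@]1(C)[C@H](N(C)Cc2ccccc2)C=C(O[Si](C)(C)C(C)(C)C)C[C@H]1CCC=C | intermediate
12 | (4S,5R)-5-(but-3-en-1-yl)-4-(1-hydroxyethyl)-4-methylcyclohex-2-en-1-one (both C9 epimers) | CC(O)[C@]1(C)C=CC(=O)C[C@H]1CCC=C | intermediate
13 | (4S,5R)-5-(but-3-en-1-yl)-4-methyl-4-[1-(triethylsilyloxy)ethyl]cyclohex-2-en-1-one (both C9 epimers) | CC(O[Si](CC)(CC)CC)[C@]1(C)C=CC(=O)C[C@H]1CCC=C | intermediate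
14 | 5-(but-3-en-1-yl)-4,6-dimethyl-4-[1-(triethylsilyloxy)ethyl]cyclohex-2-en-1-one (ring carbons bearing the butenyl and silyloxyethyl groups arranged as in 13; new methyl-bearing carbon and C9 as mixtures) | CC(O[Si](CC)(CC)CC)[C@]1(C)C=CC(=O)C(C)[C@H]1CCC=C | intermediate
15 | (4R,5S)-5-(but-3-en-1-yl)-4,6,6-trimethyl-4-[1-(triethylsilyloxy)ethyl]cyclohex-2-en-1-one (both C9 epimers) | CC(O[Si](CC)(CC)CC)[C@]1(C)C=CC(=O)C(C)(C)[C@H]1CCC=C | intermediate
16 | (3S,4R)-3-(but-3-en-1-yl)-2,2,4-trimethyl-4-[1-(triethylsilyloxy)ethyl]cyclohexan-1-one (both C9 epimers) | CC(O[Si](CC)(CC)CC)[C@]1(C)CCC(=O)C(C)(C)[C@H]1CCC=C | intermediate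
17 | hydrazone of 16 (C=N–NH2 at the former carbonyl carbon; ring stereocentres arranged as in 16) | CC(O[Si](CC)(CC)CC)[C@]1(C)CCC(=NN)C(C)(C)[C@H]1CCC=C | intermediate
18 | {1-[(1R,2R)-2-(but-3-en-1-yl)-1,3,3-trimethylcyclohexyl]ethoxy}triethylsilane (both C9 epimers) | CC(O[Si](CC)(CC)CC)[C@]1(C)CCCC(C)(C)[C@H]1CCC=C | intermediate
19 | 1-[(1R,2R)-2-(but-3-en-1-yl)-1,3,3-trimethylcyclohexyl]ethan-1-ol (both C9 epimers) | CC(O)[C@]1(C)CCCC(C)(C)[C@H]1CCC=C | intermediate
20 | 1-[(1R,2R)-2-(but-3-en-1-yl)-1,3,3-trimethylcyclohexyl]ethan-1-one | CC(=O)[C@]1(C)CCCC(C)(C)[C@H]1CCC=C | intermediate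
21 | prenyl acetate (3-methylbut-2-en-1-yl acetate) | CC(C)=CCOC(C)=O | starting material
22 | (E)-4-hydroxy-3-methylbut-2-en-1-yl acetate | CC(=O)OC/C=C(\C)CO | intermediate
23 | (E)-4-bromo-3-methylbut-2-en-1-yl acetate | CC(=O)OC/C=C(\C)CBr | intermediate
24 | (E)-6-[(1R,2R)-2-(but-3-en-1-yl)-1,3,3-trimethylcyclohexyl]-3-methyl-6-oxohex-2-en-1-yl acetate | C=CCC[C@@H]1C(C)(C)CCC[C@@]1(C)C(=O)CC/C(C)=C/COC(C)=O | intermediate
25 | (E)-3-methyl-6-oxo-6-[(1R,2R)-1,3,3-trimethyl-2-(3-oxobutyl)cyclohexyl]hex-2-en-1-yl acetate (CNP0326957.1) | CC(=O)CC[C@@H]1C(C)(C)CCC[C@@]1(C)C(=O)CC/C(C)=C/COC(C)=O | target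

Total step count: 16. Longest linear sequence: 13 steps (steps 2–12, 15 and 16, from 4 to 25).

Steps most likely to fail

Step 5. The β-alkyl group may slow the catalysed cycloaddition so much that conversion stalls, that the diene decomposes on the Lewis acid first, or that facial discrimination by the catalyst falls. The fallback replaces catalyst control by auxiliary control; it sets out from 3 and 4 and comes back at 12. Compound 4 is condensed with (2R,5R)-2,5-diphenylpyrrolidine (THF, rt) to the vinylogous amide (E)-4-[(2R,5R)-2,5-diphenylpyrrolidin-1-yl]but-3-en-2-one F1. Silylation (KN(SiMe3)2, t-BuMe2SiCl, THF, −78 °C) gives the C2-symmetric aminosilyloxydiene F2. This much more electron-rich diene should add to 3 without a Lewis acid (toluene, rt → 60 °C), one diene face being shielded by a pyrrolidine phenyl group, to give the endo formyl cycloadduct F3. MeMgBr (THF, −78 °C) then gives the carbinol F4. Aqueous HF in MeCN hydrolyses the enol ether and expels the basic auxiliary directly, so no hydride step is needed and the route is rejoined at 12. The antipodal auxiliary would be taken if a first run shows the opposite sense.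

Step 15. Proton exchange between the product ketone and unreacted enolate may lead to double alkylation, and the enolate may attack the acetate carbonyl instead of the bromide. The fallback uses an aza-enolate in place of the ketone enolate; it sets out from 20 and comes back at 24. Compound 20 is condensed with 1,1-dimethylhydrazine (EtOH, cat. TsOH, reflux) to the N,N-dimethylhydrazone F7. Deprotonation (LiN(iPr)2, THF, 0 °C) and alkylation with 23 at −78 °C should stop cleanly after one alkylation and give the hydrazone F8. Two-phase hydrolysis (aqueous oxalic acid, Et2O, rt) then returns the ketone 24 with the acetate intact.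

Step 11. Hydrazone formation at the carbonyl next to the gem-dimethyl carbon may stay incomplete, and hot alkali may move the terminal double bond inward. The fallback is a radical deoxygenation; it sets out from 16 and comes back at 18, which is then desilylated to 19 as in step 11. NaBH4 (MeOH, 0 °C) reduces 16 to the ring carbinol F5. NaH, CS2 and MeI (THF, 0 °C → rt) give the S-methyl xanthate F6. Barton–McCombie reduction (Bu3SnH, AIBN, toluene, 110 °C, high stannane concentration so that hydrogen transfer outruns 6-exo cyclisation onto the butenyl group) should give 18, and 2 M HCl in THF then gives 19.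

Further compounds
F1 | step 5 | (E)-4-[(2R,5R)-2,5-diphenylpyrrolidin-1-yl]but-3-en-2-one | CC(=O)/C=C/N1[C@@H](c2ccccc2)CC[C@@H]1c1ccccc1
F2 | step 5 | (2R,5R)-1-[(1E)-3-(tert-butyldimethylsilyloxy)buta-1,3-dien-1-yl]-2,5-diphenylpyrrolidine | C=C(O[Si](C)(C)C(C)(C)C)/C=C/N1[C@@H](c2ccccc2)CC[C@@H]1c1ccccc1
F3 | step 5 | 2-(but-3-en-1-yl)-4-(tert-butyldimethylsilyloxy)-6-[(2R,5R)-2,5-diphenylpyrrolidin-1-yl]-1-methylcyclohex-3-ene-1-carbaldehyde (ring stereocentres arranged as in 9) | O=C[C@]1(C)[C@H](N2[C@@H](c3ccccc3)CC[C@@H]2c2ccccc2)C=C(O[Si](C)(C)C(C)(C)C)C[C@H]1CCC=C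
F4 | step 5 | 1-[2-(but-3-en-1-yl)-4-(tert-butyldimethylsilyloxy)-6-[(2R,5R)-2,5-diphenylpyrrolidin-1-yl]-1-methylcyclohex-3-en-1-yl]ethan-1-ol (ring stereocentres arranged as in 11; both C9 epimers) | CC(O)[C@]1(C)[C@H](N2[C@@H](c3ccccc3)CC[C@@H]2c2ccccc2)C=C(O[Si](C)(C)C(C)(C)C)C[C@H]1CCC=C
F5 | step 11 | 3-(but-3-en-1-yl)-2,2,4-trimethyl-4-[1-(triethylsilyloxy)ethyl]cyclohexan-1-ol (ring stereocentres arranged as in 16; carbinol epimers) | CC(O[Si](CC)(CC)CC)[C@]1(C)CCC(O)C(C)(C)[C@H]1CCC=C
F6 | step 11 | O-{3-(but-3-en-1-yl)-2,2,4-trimethyl-4-[1-(triethylsilyloxy)ethyl]cyclohexyl} S-methyl carbonodithioate (ring stereocentres arranged as in 16) | CC(O[Si](CC)(CC)CC)[C@]1(C)CCC(OC(=S)SC)C(C)(C)[C@H]1CCC=C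
F7 | step 15 | (E)-N,N-dimethylhydrazone of 20 | C/C(=N\N(C)C)[C@]1(C)CCCC(C)(C)[C@H]1CCC=C
F8 | step 15 | (E)-N,N-dimethylhydrazone of 24 | CC(=O)OC/C=C(\C)CC/C(=N\N(C)C)[C@]1(C)CCCC(C)(C)[C@H]1CCC=C
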